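**Retrosynthetic overview**
1. Numbering as in eudesmanes: ring A = C1–C5, C10; ring B = C5–C10; C14 = CH3 on C10; C15 = CH2O on C4; C11(=C13H2)–C12O2Me on C7.
2. Target 23 ⇐ Mitsunobu acylation of C15–OH (21) with p-coumaric acid ⇐ Wittig methylenation of the C11 keto group ⇐ 1,4-reduction of the ene-α-keto ester 17.
3. 17 ⇐ open-chain, achiral tetraene keto ester 16: one intramolecular inverse-demand Diels–Alder reaction forms C8–C9 and C5–C10, so rings A and B form together (no ring exists before this step) and C5 and C10 are set.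
4. Enabling feature: in ring B, C7 is 1,4 to quaternary C10 with only C8H2 and C9H2 between them. Read backwards, C9=C10(CH3) is an isopropenyl dienophile and C5=C6–C7=C8 a diene whose C7 substituent (the acrylate at the α-keto ester level) activates it and binds a chiral Lewis acid; C3=C4(C15) of ring A already sits in the tether with C2 and C5 cis.
5. 16 ⇐ 4-methylpent-4-enal (1), methyl acrylate (2), 3-(trimethylsilyl)propynal (5) and dimethyl oxalate (14) by Morita–Baylis–Hillman reaction, Wittig olefination, hydroalumination/bromination and acylation.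

Key step: step 8

Remark: the enantiomer of the ligand that delivers the (4aR,8aR) adduct is used in step 8.

**Step 1**
Reactants: 1 4-methylpent-4-enal; 2 methyl acrylate
Product: 3 methyl 3-hydroxy-6-methyl-2-methylidenehept-6-enoate (racemic)
Conditions: DABCO (0.5 equiv), MeOH, rt
Reagents that add atoms: none
Why: Morita–Baylis–Hillman reaction of an unhindered aliphatic aldehyde with methyl acrylate should give the allylic alcohol, whose racemic carbinol centre is erased in step 2.

**Step 2**
Reactants: 3 methyl 3-hydroxy-6-methyl-2-methylidenehept-6-enoate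
Product: 4 methyl (2Z)-2-(bromomethyl)-6-methylhepta-2,6-dienoate
Conditions: NBS, Me2S, CH2Cl2, 0 °C → rt
Reagents that add atoms: N-bromosuccinimide O=C1CCC(=O)N1Br
Why: Corey–Kim-type activation of the hydroxyl as an alkoxysulfonium salt and SN2′ attack of bromide should give the rearranged allylic bromide as the preferred isomer with the ester trans to the alkyl chain, which later places C2 and C5 cis on C3=C4; no stereocentre remains.

**Step 3**
Reactants: 4 methyl (2Z)-2-(bromomethyl)-6-methylhepta-2,6-dienoate; 5 3-(trimethylsilyl)prop-2-ynal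
Product: 9 methyl (2E)-2-[(1E)-but-1-en-3-yn-1-yl]-6-methylhepta-2,6-dienoate, via allylic tributylphosphonium bromide 6 (not isolated), via allylic phosphorus ylide 7 (not isolated), via trimethylsilyl dienyne ester 8 (not isolated)
Conditions: PBu3, THF, rt; KOt-Bu, −78 °C; 5, −78 °C → rt; then K2CO3 (cat.), MeOH, rt
Reagents that add atoms: none
Why: Wittig olefination with an allylic tributylphosphonium ylide is E-selective, so C5=C6 should be E, and K2CO3/MeOH then removes the alkynyl silyl group by protodesilylation; no stereocentre.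

**Step 4**
Reactants: 9 methyl (2E)-2-[(1E)-but-1-en-3-yn-1-yl]-6-methylhepta-2,6-dienoate
Product: 10 (2E)-2-[(1E)-but-1-en-3-yn-1-yl]-6-methylhepta-2,6-dien-1-ol
Conditions: i-Bu2AlH (2.2 equiv), CH2Cl2, −78 °C; aq. potassium sodium tartrate
Reagents that add atoms: none
Why: 1,2-reduction of the conjugated methyl ester with i-Bu2AlH at low temperature should give the primary allylic alcohol (C15) without touching the alkyne or the alkenes; no stereocentre.

**Step 5**
Reactants: 10 (2E)-2-[(1E)-but-1-en-3-yn-1-yl]-6-methylhepta-2,6-dien-1-ol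
Product: 11 tert-butyl{[(2E)-2-[(1E)-but-1-en-3-yn-1-yl]-6-methylhepta-2,6-dien-1-yl]oxy}dimethylsilane
Conditions: TBSCl, imidazole, CH2Cl2, 0 °C → rt
Reagents that add atoms: tert-butyldimethylsilyl chloride CC(C)(C)[Si](C)(C)Cl
Why: standard silylation of a primary alcohol protects C15–OH against the organometallic steps that follow; no stereocentre.

**Step 6**
Reactants: 11 tert-butyl{[(2E)-2-[(1E)-but-1-en-3-yn-1-yl]-6-methylhepta-2,6-dien-1-yl]oxy}dimethylsilane
Product: 13 (3E,5E)-2-bromo-5-({[tert-butyl(dimethyl)silyl]oxy}methyl)-9-methyldeca-1,3,5,9-tetraene, via dienyl diisobutylalane 12 (not isolated)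
Conditions: i-Bu2AlH (1.3 equiv), NiCl2(dppp) (3 mol %), THF, 0 °C → rt; then NBS, −78 → 0 °C
Reagents that add atoms: N-bromosuccinimide O=C1CCC(=O)N1Br
Why: nickel-catalysed hydroalumination of a terminal alkyne with i-Bu2AlH is α-(Markovnikov)-selective and places aluminium on C7, and brominolysis of the C–Al bond with NBS then gives the 2-bromo-1,3-diene; no stereocentre.

**Step 7**
Reactants: 13 (3E,5E)-2-bromo-5-({[tert-butyl(dimethyl)silyl]oxy}methyl)-9-methyldeca-1,3,5,9-tetraene; 14 dimethyl oxalate
Product: 16 methyl (4E,6E)-6-({[tert-butyl(dimethyl)silyl]oxy}methyl)-10-methyl-3-methylidene-2-oxoundeca-4,6,10-trienoate, via 2-lithiodiene 15 (not isolated)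
Conditions: t-BuLi (2.1 equiv), Et2O, −78 °C; transfer into 14 (3 equiv), THF, −78 °C; AcOH, −78 °C; cold work-up, used at once
Reagents that add atoms: none
Why: bromine–lithium exchange gives the 2-lithiodiene, and its acylation with excess dimethyl oxalate stops at the tetrahedral adduct at −78 °C, which releases the α-keto ester on quench; no stereocentre.

**Step 8**
Reactants: 16 methyl (4E,6E)-6-({[tert-butyl(dimethyl)silyl]oxy}methyl)-10-methyl-3-methylidene-2-oxoundeca-4,6,10-trienoate
Product: 17 methyl 2-[(4aR,8aR)-8-({[tert-butyl(dimethyl)silyl]oxy}methyl)-4a-methyl-3,4,4a,5,6,8a-hexahydronaphthalen-2-yl]-2-oxoacetate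
Conditions: Cu(OTf)2 (10 mol %), t-Bu-box [2,2′-(propane-2,2-diyl)bis(4-tert-butyl-4,5-dihydrooxazole)] (11 mol %, of the hand that furnishes 17), 4 Å MS, CH2Cl2 (0.01 mol/L), −40 °C → rt
Reagents that add atoms: none
Why: Proposed new method: chelation of the 1,2-dicarbonyl unit of 16 by the Cu(OTf)2/bis(oxazoline) Lewis acid should lower the LUMO of the 2-acyl diene C5=C6–C7=C8 so that it takes up the tethered, electron-rich 1,1-disubstituted alkene C9=C10 in a concerted, asynchronous inverse-electron-demand [4+2] cycloaddition in which C8–C9 bonding runs ahead of C5–C10 (positive charge on tertiary C10, negative charge in the copper dienolate). The closest known reaction types are the inverse-demand hetero-Diels–Alder reactions of β,γ-unsaturated α-keto esters under the same kind of catalyst and the thermal type 1 intramolecular Diels–Alder reactions of isopropenyl-terminated trienes, neither of which has been shown for a catalytic asymmetric carbocyclic closure of a 2-acyl diene. Ring B closes by the [4+2] bond pair C8–C9/C5–C10 and ring A closes with it as the six-membered tether ring C10–C1–C2–C3=C4–C5, which requires the cis placement of C2 and C5 on C3=C4 and the E geometry of C5=C6 built in steps 2 and 3. C10 and C5 arise together: their relative configuration (H-5 anti to CH3-10, trans ring fusion) should come from the anti transition state with the chain C1–C2 exo and the small methyl group endo, and their absolute configuration (4aR,8aR) from the tert-butyl groups of the ligand, which should shield one face of the chelated keto ester plane and thus of the diene terminus C8. The step needs carbocyclic over hetero-[4+2] and ene periselectivity, anti over syn ring fusion and one diene face; the first is secured by the tether (O–C10 bonding would demand a bridged ten-membered ring), the second is expected from the exo preference of the chain held by the planar C3=C4–C5 unit but is not secured by a strong substrate element, and the third rests on the catalyst. Dilution suppresses intermolecular cycloaddition of the activated diene.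

**Step 9**
Reactants: 17 methyl 2-[(4aR,8aR)-8-({[tert-butyl(dimethyl)silyl]oxy}methyl)-4a-methyl-3,4,4a,5,6,8a-hexahydronaphthalen-2-yl]-2-oxoacetate
Product: 19 methyl 2-[(2R,4aR,8aR)-8-({[tert-butyl(dimethyl)silyl]oxy}methyl)-4a-methyl-1,2,3,4,4a,5,6,8a-octahydronaphthalen-2-yl]-2-oxoacetate, via dimethylphenylsilyl enol ether 18 (not isolated)
Conditions: [(Ph3P)CuH]6 (5 mol %), PhMe2SiH (1.5 equiv), toluene, 0 °C → rt; then K2CO3, MeOH, 0 °C → rt
Reagents that add atoms: none
Why: copper hydride-catalysed 1,4-hydrosilylation of the ene-α-keto ester gives the silyl enol ether (the isolated C3=C4 is inert), and methanolysis under equilibrating conditions protonates C7 to the thermodynamically favoured isomer with the keto ester equatorial on the chair of ring B (7R, H-7 axial and cis to H-5).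

**Step 10**
Reactants: 19 methyl 2-[(2R,4aR,8aR)-8-({[tert-butyl(dimethyl)silyl]oxy}methyl)-4a-methyl-1,2,3,4,4a,5,6,8a-octahydronaphthalen-2-yl]-2-oxoacetate
Product: 20 methyl 2-[(2R,4aR,8aR)-8-({[tert-butyl(dimethyl)silyl]oxy}methyl)-4a-methyl-1,2,3,4,4a,5,6,8a-octahydronaphthalen-2-yl]prop-2-enoate
Conditions: Ph3PCH3Br, KN(SiMe3)2, THF, 0 °C; then 19, −78 → 0 °C
Reagents that add atoms: methyltriphenylphosphonium bromide C[P+](c1ccccc1)(c1ccccc1)c1ccccc1.[Br-]
Why: Wittig methylenation of the keto carbonyl of the α-keto ester (far more electrophilic than the ester) gives the 2-substituted acrylate C11=C13, and any equilibration of C7 through the enolate returns the same equatorial isomer.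

**Step 11**
Reactants: 20 methyl 2-[(2R,4aR,8aR)-8-({[tert-butyl(dimethyl)silyl]oxy}methyl)-4a-methyl-1,2,3,4,4a,5,6,8a-octahydronaphthalen-2-yl]prop-2-enoate
Product: 21 methyl 2-[(2R,4aR,8aR)-8-(hydroxymethyl)-4a-methyl-1,2,3,4,4a,5,6,8a-octahydronaphthalen-2-yl]prop-2-enoate
Conditions: HF·pyridine, pyridine, THF, 0 °C → rt
Reagents that add atoms: none
Why: fluoride cleavage of the primary silyl ether under buffered, non-basic conditions frees C15–OH without conjugate addition to the acrylate; no stereocentre is touched.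

**Step 12**
Reactants: 21 methyl 2-[(2R,4aR,8aR)-8-(hydroxymethyl)-4a-methyl-1,2,3,4,4a,5,6,8a-octahydronaphthalen-2-yl]prop-2-enoate; 22 (2E)-3-(4-hydroxyphenyl)prop-2-enoic acid (p-coumaric acid)
Product: 23 methyl 2-[(2R,4aR,8aR)-8-({[(2E)-3-(4-hydroxyphenyl)prop-2-enoyl]oxy}methyl)-4a-methyl-1,2,3,4,4a,5,6,8a-octahydronaphthalen-2-yl]prop-2-enoate (target)
Conditions: PPh3, DIAD, THF, 0 °C → rt
Reagents that add atoms: none
Why: Mitsunobu esterification, in which the carboxylic acid is far more acidic than the phenol and is the nucleophile that displaces the primary allylic oxyphosphonium group at C15 (SN2), so the p-coumarate should form without phenol protection and with the E-alkene intact.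

**Compound list**
1 | 4-methylpent-4-enal | C=C(C)CCC=O | starting material
2 | methyl acrylate | C=CC(=O)OC | starting material
3 | methyl 3-hydroxy-6-methyl-2-methylidenehept-6-enoate (racemic) | C=C(C)CCC(O)C(=C)C(=O)OC | intermediate
4 | methyl (2Z)-2-(bromomethyl)-6-methylhepta-2,6-dienoate | C=C(C)CC/C=C(\CBr)C(=O)OC | intermediate
5 | 3-(trimethylsilyl)prop-2-ynal | C[Si](C)(C)C#CC=O | starting material
6 | tributyl[(2Z)-2-(methoxycarbonyl)-6-methylhepta-2,6-dien-1-yl]phosphonium bromide | C=C(C)CC/C=C(\C[P+](CCCC)(CCCC)CCCC)C(=O)OC.[Br-] | intermediate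
7 | methyl (2Z)-6-methyl-2-[(tributylphosphoranylidene)methyl]hepta-2,6-dienoate | C=C(C)CC/C=C(\C=P(CCCC)(CCCC)CCCC)C(=O)OC | intermediate
8 | methyl (2E)-6-methyl-2-[(1E)-4-(trimethylsilyl)but-1-en-3-yn-1-yl]hepta-2,6-dienoate | C=C(C)CC/C=C(\C=C\C#C[Si](C)(C)C)C(=O)OC | intermediate
9 | methyl (2E)-2-[(1E)-but-1-en-3-yn-1-yl]-6-methylhepta-2,6-dienoate | C=C(C)CC/C=C(\C=C\C#C)C(=O)OC | intermediate
10 | (2E)-2-[(1E)-but-1-en-3-yn-1-yl]-6-methylhepta-2,6-dien-1-ol | C=C(C)CC/C=C(\C=C\C#C)CO | intermediate
11 | tert-butyl{[(2E)-2-[(1E)-but-1-en-3-yn-1-yl]-6-methylhepta-2,6-dien-1-yl]oxy}dimethylsilane | C=C(C)CC/C=C(\C=C\C#C)CO[Si](C)(C)C(C)(C)C | intermediate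
12 | [(3E,5E)-5-({[tert-butyl(dimethyl)silyl]oxy}methyl)-9-methyldeca-1,3,5,9-tetraen-2-yl]bis(2-methylpropyl)alane | C=C(C)CC/C=C(\C=C\C(=C)[Al](CC(C)C)CC(C)C)CO[Si](C)(C)C(C)(C)C | intermediate
13 | (3E,5E)-2-bromo-5-({[tert-butyl(dimethyl)silyl]oxy}methyl)-9-methyldeca-1,3,5,9-tetraene | C=C(C)CC/C=C(\C=C\C(Br)=C)CO[Si](C)(C)C(C)(C)C | intermediate
14 | dimethyl oxalate | COC(=O)C(=O)OC | starting material
15 | [(3E,5E)-5-({[tert-butyl(dimethyl)silyl]oxy}methyl)-9-methyldeca-1,3,5,9-tetraen-2-yl]lithium | C=C(C)CC/C=C(\C=C\C([Li])=C)CO[Si](C)(C)C(C)(C)C | intermediate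
16 | methyl (4E,6E)-6-({[tert-butyl(dimethyl)silyl]oxy}methyl)-10-methyl-3-methylidene-2-oxoundeca-4,6,10-trienoate | C=C(C)CC/C=C(\C=C\C(=C)C(=O)C(=O)OC)CO[Si](C)(C)C(C)(C)C | intermediate
17 | methyl 2-[(4aR,8aR)-8-({[tert-butyl(dimethyl)silyl]oxy}methyl)-4a-methyl-3,4,4a,5,6,8a-hexahydronaphthalen-2-yl]-2-oxoacetate | COC(=O)C(=O)C1=C[C@H]2C(CO[Si](C)(C)C(C)(C)C)=CCC[C@]2(C)CC1 | intermediate
18 | methyl 2-[(4aR,8aR)-8-({[tert-butyl(dimethyl)silyl]oxy}methyl)-4a-methyl-3,4,4a,5,6,8a-hexahydronaphthalen-2(1H)-ylidene]-2-{[dimethyl(phenyl)silyl]oxy}acetate | COC(=O)C(O[Si](C)(C)c1ccccc1)=C1CC[C@@]2(C)CCC=C(CO[Si](C)(C)C(C)(C)C)[C@@H]2C1 | intermediate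
19 | methyl 2-[(2R,4aR,8aR)-8-({[tert-butyl(dimethyl)silyl]oxy}methyl)-4a-methyl-1,2,3,4,4a,5,6,8a-octahydronaphthalen-2-yl]-2-oxoacetate | COC(=O)C(=O)[C@@H]1CC[C@@]2(C)CCC=C(CO[Si](C)(C)C(C)(C)C)[C@@H]2C1 | intermediate
20 | methyl 2-[(2R,4aR,8aR)-8-({[tert-butyl(dimethyl)silyl]oxy}methyl)-4a-methyl-1,2,3,4,4a,5,6,8a-octahydronaphthalen-2-yl]prop-2-enoate | C=C(C(=O)OC)[C@@H]1CC[C@@]2(C)CCC=C(CO[Si](C)(C)C(C)(C)C)[C@@H]2C1 | intermediate
21 | methyl 2-[(2R,4aR,8aR)-8-(hydroxymethyl)-4a-methyl-1,2,3,4,4a,5,6,8a-octahydronaphthalen-2-yl]prop-2-enoate | C=C(C(=O)OC)[C@@H]1CC[C@@]2(C)CCC=C(CO)[C@@H]2C1 | intermediate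
22 | (2E)-3-(4-hydroxyphenyl)prop-2-enoic acid | OC(=O)/C=C/c1ccc(O)cc1 | starting material
23 | methyl 2-[(2R,4aR,8aR)-8-({[(2E)-3-(4-hydroxyphenyl)prop-2-enoyl]oxy}methyl)-4a-methyl-1,2,3,4,4a,5,6,8a-octahydronaphthalen-2-yl]prop-2-enoate | C=C(C(=O)OC)[C@@H]1CC[C@@]2(C)CCC=C(COC(=O)/C=C/c3ccc(O)cc3)[C@@H]2C1 | target

**Step count and risks**
Total step count: 12. Longest linear sequence: 12 steps (1 → 23).

Steps most likely to fail:

1. Step 8 (Proposed new method). What may go wrong: poor discrimination between the two diene faces and between anti and syn ring fusion; the activated keto ester may also be diverted into ene, hetero-cycloaddition or oligomerisation pathways. Fallback (auxiliary control, known reaction types): setting out from 13, bromine–lithium exchange as in step 7 gives 15, which is acylated with 8-phenylmenthyl chlorooxoacetate, of the handedness that delivers the (4aR,8aR) adduct, to the 8-phenylmenthyl dienyl keto ester F1. An intramolecular Diels–Alder reaction of F1 under chelation by achiral SnCl4 (CH2Cl2, −78 °C), with one face of the chelated keto ester shielded by the phenyl group of the auxiliary, should give the 8-phenylmenthyl cycloadduct F2. Copper hydride hydrosilylation as in step 9 gives the 8-phenylmenthyl silyl enol ether F3. Methanolysis of F3 with NaOMe/MeOH cleaves the silyl group, exchanges the activated α-keto ester for the methyl ester and releases the auxiliary, returning to the route at 19. This fallback addresses the facial selectivity only; a cis-fused isomer would still have to be separated.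

2. Step 7. What may go wrong: double addition of the organolithium to the oxalate, and self-cycloaddition of the 2-acyl diene during work-up. Fallback (change of oxidation level): setting out from 13, the lithiodiene 15 is added to methyl glyoxylate at −78 °C to give the stable, storable methyl 2-hydroxy ester F4. Dess–Martin oxidation of F4 (NaHCO3, CH2Cl2, 0 °C) immediately before the cycloaddition returns to the route at 16.

3. Step 6. What may go wrong: loss of α-regioselectivity on the conjugated enyne, or competing hydroalumination of the diene and isopropenyl units. Fallback (bromine brought in with the aldehyde): setting out from 4, the ylide 7 is made as in step 3 and condensed with 2-bromoacrolein (from acrolein by bromination and dehydrobromination) to give the bromotriene ester F5. Reduction with i-Bu2AlH as in step 4 gives the bromotriene alcohol F6, and silylation as in step 5 returns to the route at 13.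

**Further compounds**
F1 | step 8 | 5-methyl-2-(2-phenylpropan-2-yl)cyclohexyl (4E,6E)-6-({[tert-butyl(dimethyl)silyl]oxy}methyl)-10-methyl-3-methylidene-2-oxoundeca-4,6,10-trienoate (8-phenylmenthyl group drawn without its configuration in F1–F3) | C=C(C)CC/C=C(\C=C\C(=C)C(=O)C(=O)OC1CC(C)CCC1C(C)(C)c1ccccc1)CO[Si](C)(C)C(C)(C)C
F2 | step 8 | 5-methyl-2-(2-phenylpropan-2-yl)cyclohexyl 2-[(4aR,8aR)-8-({[tert-butyl(dimethyl)silyl]oxy}methyl)-4a-methyl-3,4,4a,5,6,8a-hexahydronaphthalen-2-yl]-2-oxoacetate | O=C(C(=O)OC1CC(C)CCC1C(C)(C)c1ccccc1)C1=C[C@H]2C(CO[Si](C)(C)C(C)(C)C)=CCC[C@]2(C)CC1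
F3 | step 8 | 5-methyl-2-(2-phenylpropan-2-yl)cyclohexyl 2-[(4aR,8aR)-8-({[tert-butyl(dimethyl)silyl]oxy}methyl)-4a-methyl-3,4,4a,5,6,8a-hexahydronaphthalen-2(1H)-ylidene]-2-{[dimethyl(phenyl)silyl]oxy}acetate | O=C(OC1CC(C)CCC1C(C)(C)c1ccccc1)C(O[Si](C)(C)c1ccccc1)=C1CC[C@@]2(C)CCC=C(CO[Si](C)(C)C(C)(C)C)[C@@H]2C1
F4 | step 7 | methyl (4E,6E)-6-({[tert-butyl(dimethyl)silyl]oxy}methyl)-2-hydroxy-10-methyl-3-methylideneundeca-4,6,10-trienoate (racemic) | C=C(C)CC/C=C(\C=C\C(=C)C(O)C(=O)OC)CO[Si](C)(C)C(C)(C)C
F5 | step 6 | methyl (2E)-2-[(1E)-3-bromobuta-1,3-dien-1-yl]-6-methylhepta-2,6-dienoate | C=C(C)CC/C=C(\C=C\C(Br)=C)C(=O)OC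
F6 | step 6 | (2E)-2-[(1E)-3-bromobuta-1,3-dien-1-yl]-6-methylhepta-2,6-dien-1-ol | C=C(C)CC/C=C(\C=C\C(Br)=C)CO
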